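The earlier runs and the new flask are calculated with made-up constants; scatter was added.

Which of larch and alder ends with the longer chains, and how long are they?

| flask | free monomer | transfer agent | initiator | remark | time |
|---|---|---|---|---|---|
| eta | 0.022 M | 0.50 mM | 2.5 mM | run made earlier |  |
| alpha | 0.067 M | 0.50 mM | 2.5 mM | run made earlier |  |
| larch | 0.050 M | 0.500 mM | 2.5 mM |  | 80 min |
| alder | 0.015 M | 0.500 mM | 2.5 mM |  | 80 min |

| eta: time / min | eta: monomer in chains / % | alpha: time / min | alpha: monomer in chains / % |
|---|---|---|---|
| 10.0 | 26 | 10.0 | 24 |
| 30.0 | 47 | 30.0 | 49 |
| 50.0 | 62 | 50.0 | 57 |
| 80.0 | 74 | 80.0 | 62 |

(standard deviation of a reading: 2 percentage points)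

1. which of the two ends with the longer chains by the average number of monomer units in a chain (chains begun, living or dead) ("neither" if they lie within 10%) (larch / alder / neither)
2. average number of monomer units in a chain (chains begun, living or dead) at the end, larch
3. average number of monomer units in a chain (chains begun, living or dead) at the end, alder

The length is a ratio, so I reckon top and bottom apart. For the top, at 80 min eta has 74% of its charge in chains and alpha 62%, each reading carrying a scatter of 2 percentage points. The fraction reads lower in alpha, the run with the larger charge, so I draw a straight line in charge through the two runs, and for alder I extend it below eta's charge:

larch: fraction in chains 66.5%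

alder: fraction in chains 75.9%

The bottom is a guess. As the zero of the scale I take one chain per initiator charged, an initiator efficiency of one, and I let the transfer agent end chains without beginning any. Then:

larch: 13.3 units per initiator, the fraction in chains times the free monomer charged per initiator charged

alder: 4.55 units per initiator

The weak link is whether the initiator is used up in time. In eta, the logarithm of charge over what is not in chains reads as growing by 0.0301 /min up to 10.0 min, but by 0.0167 /min from there to 30.0 min. This later reading is slower, and I take it, as a guess, for a supply of new chains ending early in eta. So I keep the count of 2.5 mM and commit to larch as longer, by a factor of 2.92.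

The forecast also says larch, but with 52 units in larch and 18 in alder, on the words “so I take about 0.65 mM”, against my 2.5 mM. My length for larch is shorter.

The flask gives larch, with 13.1 units in larch and 4.51 in alder. Larch has 0% of its initiator left at 80.0 min. Units per initiator, taken with the 65.6% of larch's charge in chains, come to 13.1, beside my 13.3 from the earlier runs. The count of chains is where my reckoning and the forecast part.

    free monomer + initiator → living end + monomer in chains (k = 23.4 /M/min)
    free monomer + living end → monomer in chains + living end, rate k2*[living end]*[free monomer] (k = 13.1 /M/min)
    living end + transfer agent → dead chain (kL = 311 /M/min)
    living end + monomer in chains → dead end A (k = 0.697 /M/min)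
    living end → dead end B (k = 0.00585 /min)

In a neighbour of alder with 0.025 M of free monomer, the same line gives a fraction of 73.2%, hence 7.32 units per initiator. The computed flask gives 7.18 units.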